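Readings and results were computed on assumed constants; the scatter is artificial.

**Slow growth.** Slowness is a gift: the elm run at −10 °C shows 0.6% of target after 5.00 h, against a scatter of 0.5 percentage points, and a flask this slow we can reckon by hand before any computer is asked. We take target as made from starting material and partner in one second-order step, with the two charged nearly equal, and we leave the rival reagent out. Integrated, fraction made over fraction left grows in proportion to time, so the fraction made is t/(t+τ). Here τ is the clock, the time in which the charge falls to half, and it runs inversely to concentration.

| flask | starting material | partner | rival reagent | temperature | remark | time |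
|---|---|---|---|---|---|---|
| maple | 0.40 M | 0.95 equiv | 1.1 equiv | −10 °C | run made earlier |  |
| oak | 1.6 M | 0.95 equiv | 1.1 equiv | 40 °C | run made earlier |  |
| elm | 0.80 M | 1.4 equiv | 1.1 equiv | −10 °C | run made earlier |  |
| east | 0.80 M | 0.950 equiv | 1.10 equiv | −5 °C |  | 8.0 h |
| west | 0.80 M | 0.950 equiv | 1.10 equiv | 85 °C |  | 8.0 h |
| north-west | 0.80 M | 0.950 equiv | 1.10 equiv | 55 °C |  | 8.0 h |
| north | 0.80 M | 0.950 equiv | 1.10 equiv | 25 °C |  | 8.0 h |

maple run (percent of the starting material charged): time / h: target / % = 1.33: 0.3; 2.50: 0.4; 4.00: 0; 5.00: 0.9

oak run (percent of the starting material charged): time / min: target / % = 4.00: 5.5; 10.0: 14.5; 20.0: 22.0; 30.0: 28.8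

elm run (percent of the starting material charged): time / h: target / % = 0.667: 0; 1.50: 0; 3.00: 0.4; 5.00: 0.6

(readings scatter by 0.5 percentage points)

1. the flask that comes out highest in amount of target, in percent of the starting material charged, or "all alike" when all lie within 1.5 percentage points (east / west / north-west / north / all alike)
2. target at the end, in percent of the starting material charged, east
3. target at the end, in percent of the starting material charged, west
4. target at the end, in percent of the starting material charged, north-west
5. target at the end, in percent of the starting material charged, north

**The rungs.** The last oak reading gives a clock of 74.2 min, so 2.47 h at 0.80 M and 40 °C. The last elm reading, scaled for its 1.4 equiv of partner, gives 1230 h at −10 °C, a rough figure, since that reading carries a scatter of 0.5 points. Spacing the logarithm of the clock evenly in temperature between these two, we get 0.00926 h for west, 0.384 h for north-west, 15.9 h for north and 660 h for east, this last being east's clock.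

**Against the time.** The clock of north-west is shorter than the 8.0 h asked, and that of west shorter still. On this reckoning these two flasks finish early, with the partner charge of 0.950 equiv as ceiling, and their target then sits for hours, while the oak readings end at 30.0 min. For those two we commit to the ceiling and no further. North's clock is longer than the time, which gives 33.4%, and east's is far longer, which gives 1.20%.

**The result.** The forecast named north-west, with 2.3% for east, 62% for west, 74% for north-west and 40% for north, and said “North-west is my likely best”. The flasks give 1.45% for east, 26.1% for west, 11.6% for north-west and 33.2% for north, so north is highest.

    starting material + partner → target (k = 0.118 /M/h, Ea = 86.0 kJ/mol)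
    starting material + rival reagent → side product (k = 0.00649 /M/h, Ea = 83.0 kJ/mol)
    target ⇌ isomer of the product (K = 22.0, k = 0.0441 /h, Ea = 99.0 kJ/mol, ΔH = −33.0 kJ/mol)
    (constants at 25 °C)

**Where it parts.** East's 1.45% stands beside our 1.20%, and north-west has 1.66% of its starting material left. But north-west ends with 74.5% of isomer of the product against 11.6% of target, and from the coldest to the hottest flask the loss of target to isomer of the product speeds up by a factor of 70000, the making of target by 16000.

**Second flask.** Take east with 2.0 M of starting material, the equivalents, temperature and time held: its clock shortens to 264 h, which gives 2.94%. The computed flask gives 3.55%.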